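**Assumption:** the SMILES is read literally. The aryl-bearing carbon (C7) is R and the methyl-bearing carbon (C8) is S, which is the cis-2,3-disubstituted dioxane. Neolignan numbering is used throughout, with C9 as the methyl carbon.

## Retrosynthetic overview
1. Only one ring is made, since both arenes are bought. The 1,4-dioxane ring is closed last at C7–O by an intramolecular Mitsunobu SN2 (inversion), taking threo-(7S,8S) phenol-alcohol 21 to cis-(7R,8S) 23.
2. The C9 methyl comes from CH2OTs, then CH2OH, then the imide carbonyl of aldol adduct 16. The C7-OH is masked as TBS and the phenol as TIPS.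
3. The key C7–C8 bond is made by an Evans boron syn-aldol of N-(aryloxyacetyl)oxazolidinone 12 with 3,4,5-trimethoxybenzaldehyde 13. This sets both stereocentres and already carries the C8–O–aryl ether.
4. Imide 12 comes from acid 9, which comes from 5-bromosalicylaldehyde 1. The OH (para to Br) is alkylated, CHO becomes the second oxygen (Baeyer–Villiger) and Br becomes allyl (Stille), so the starting material fixes the catechol regiochemistry.

## Route

**Step 1**
Reactants: 1 5-bromo-2-hydroxybenzaldehyde; 2 tert-butyl bromoacetate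
Product: 3 tert-butyl 2-(4-bromo-2-formylphenoxy)acetate
Conditions: K2CO3, DMF, rt
Reagents that add atoms: tert-butyl bromoacetate (2), BrCC(=O)OC(C)(C)C
Why: Williamson ether synthesis of an acidic phenol with an activated primary bromide; at rt the aldehyde does not condense to the benzofuran.

**Step 2**
Reactants: 3 tert-butyl 2-(4-bromo-2-formylphenoxy)acetate
Product: 5 tert-butyl 2-(4-bromo-2-hydroxyphenoxy)acetate, via aryl formate 4 (not isolated)
Conditions: mCPBA, CH2Cl2, rt; then Et3N (cat.), MeOH, rt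
Reagents that add atoms: mCPBA, O=C(OO)c1cccc(Cl)c1
Why: Baeyer–Villiger oxidation in which the ortho-alkoxy aryl group migrates, followed by mild methanolysis of the labile aryl formate; the hindered tert-butyl ester neither transesterifies nor lactonises.

**Step 3**
Reactants: 5 tert-butyl 2-(4-bromo-2-hydroxyphenoxy)acetate
Product: 6 tert-butyl 2-{4-bromo-2-[(triisopropylsilyl)oxy]phenoxy}acetate
Conditions: TIPSCl, imidazole, DMF, rt
Reagents that add atoms: TIPSCl, CC(C)[Si](Cl)(C(C)C)C(C)C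
Why: Standard phenol silylation; because the neighbouring oxygen is already alkylated, no O-to-O silyl migration can scramble the regiochemistry.

**Step 4**
Reactants: 6 tert-butyl 2-{4-bromo-2-[(triisopropylsilyl)oxy]phenoxy}acetate; 7 allyltributylstannane
Product: 8 tert-butyl 2-{4-allyl-2-[(triisopropylsilyl)oxy]phenoxy}acetate
Conditions: Pd(PPh3)4 (5 mol %), toluene, 110 °C, degassed
Reagents that add atoms: allyltributylstannane (7), C=CC[Sn](CCCC)(CCCC)CCCC
Why: Stille cross-coupling under neutral, base- and fluoride-free conditions, so the ester and silyl ether survive and the allyl group is not isomerised to propenyl.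

**Step 5**
Reactants: 8 tert-butyl 2-{4-allyl-2-[(triisopropylsilyl)oxy]phenoxy}acetate
Product: 9 2-{4-allyl-2-[(triisopropylsilyl)oxy]phenoxy}acetic acid
Conditions: TFA/CH2Cl2 (1:3), 0 °C → rt
Reagents that add atoms: none
Why: Acidolysis of the tert-butyl ester through the tert-butyl cation; phenolic TIPS ethers are very acid-stable and a monosubstituted alkene is not attacked by dilute TFA.

**Step 6**
Reactants: 9 2-{4-allyl-2-[(triisopropylsilyl)oxy]phenoxy}acetic acid; 10 (R)-4-benzyloxazolidin-2-one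
Product: 12 (R)-3-(2-{4-allyl-2-[(triisopropylsilyl)oxy]phenoxy}acetyl)-4-benzyloxazolidin-2-one, via mixed pivalic anhydride 11 (not isolated)
Conditions: PivCl, Et3N, THF, −20 °C; then LiCl, 10, −20 °C → rt
Reagents that add atoms: (R)-4-benzyloxazolidin-2-one (10), O=C1N[C@H](Cc2ccccc2)CO1; pivaloyl chloride, CC(C)(C)C(=O)Cl (atoms only in intermediate 11)
Why: Mixed-anhydride N-acylation in which the Li-activated oxazolidinone attacks the unhindered aryloxyacetyl carbonyl rather than the pivaloyl one.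

**Step 7 (key C–C bond)**
Reactants: 12 (R)-3-(2-{4-allyl-2-[(triisopropylsilyl)oxy]phenoxy}acetyl)-4-benzyloxazolidin-2-one; 13 3,4,5-trimethoxybenzaldehyde
Product: 16 (R)-3-[(2R,3S)-2-{4-allyl-2-[(triisopropylsilyl)oxy]phenoxy}-3-hydroxy-3-(3,4,5-trimethoxyphenyl)propanoyl]-4-benzyloxazolidin-2-one, via Z-boron enolate 14 (not isolated), via boron aldolate 15 (not isolated)
Conditions: n-Bu2BOTf, Et3N, CH2Cl2, −78 → 0 °C; 13, −78 → 0 °C; then pH 7 buffer, MeOH, 30 % H2O2, 0 °C
Reagents that add atoms: 3,4,5-trimethoxybenzaldehyde (13), COc1cc(C=O)cc(OC)c1OC; di-n-butylboron triflate, CCCCB(CCCC)OS(=O)(=O)C(F)(F)F (boron only in intermediates 14 and 15)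
Why: Evans syn-aldol (glycolate type) in which the Z-boron enolate reacts through a closed Zimmerman–Traxler chair with the benzyl group of the (R)-auxiliary blocking one enolate face, setting C8 (= C2, R here) and C7 (= C3, S) together as the syn/threo pair.

**Step 8**
Reactants: 16 syn-aldol adduct
Product: 17 (R)-3-[(2R,3S)-2-{4-allyl-2-[(triisopropylsilyl)oxy]phenoxy}-3-[(tert-butyldimethylsilyl)oxy]-3-(3,4,5-trimethoxyphenyl)propanoyl]-4-benzyloxazolidin-2-one
Conditions: TBSOTf, 2,6-lutidine, CH2Cl2, 0 °C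
Reagents that add atoms: TBSOTf, CC(C)(C)[Si](C)(C)OS(=O)(=O)C(F)(F)F
Why: Silylation under non-nucleophilic, weakly basic conditions blocks retro-aldol, oxetane formation and Grob fragmentation in the following steps without touching either stereocentre.

**Step 9**
Reactants: 17 TBS-protected aldol adduct
Product: 18 (2S,3S)-2-{4-allyl-2-[(triisopropylsilyl)oxy]phenoxy}-3-[(tert-butyldimethylsilyl)oxy]-3-(3,4,5-trimethoxyphenyl)propan-1-ol
Conditions: LiBH4, MeOH (1 equiv), THF/Et2O, 0 °C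
Reagents that add atoms: none
Why: Reductive removal of the Evans auxiliary by hydride attack at the more electrophilic exocyclic carbonyl; alkene and silyl ethers tolerate it and the geometry is unchanged (C8 is now called S only because CH2OH ranks below C7).

**Step 10**
Reactants: 18 primary alcohol
Product: 19 (2S,3S)-2-{4-allyl-2-[(triisopropylsilyl)oxy]phenoxy}-3-[(tert-butyldimethylsilyl)oxy]-3-(3,4,5-trimethoxyphenyl)propyl 4-methylbenzenesulfonate
Conditions: TsCl, Et3N, DMAP (cat.), CH2Cl2, 0 °C → rt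
Reagents that add atoms: TsCl, Cc1ccc(cc1)S(=O)(=O)Cl
Why: Sulfonylation of the only free hydroxyl group, with the reaction at oxygen so that no stereocentre is involved.

**Step 11**
Reactants: 19 primary tosylate
Product: 20 tert-butyl{[(1S,2S)-2-{4-allyl-2-[(triisopropylsilyl)oxy]phenoxy}-1-(3,4,5-trimethoxyphenyl)propyl]oxy}dimethylsilane
Conditions: LiEt3BH (3 equiv), THF, 0 °C → rt
Reagents that add atoms: none
Why: SN2 hydride displacement of a primary sulfonate by Super-Hydride, which copes with β-branched substrates and leaves the alkene, aryl ethers and silyl ethers alone, turning C9 into the methyl group.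

**Step 12**
Reactants: 20 bis-silyl ether
Product: 21 5-allyl-2-{[(1S,2S)-1-hydroxy-1-(3,4,5-trimethoxyphenyl)propan-2-yl]oxy}phenol
Conditions: TBAF (3 equiv), THF, 0 °C → rt
Reagents that add atoms: none
Why: Fluoride-driven desilylation frees the phenol and the benzylic alcohol in one acid-free operation, so the benzylic centre cannot ionise and the threo-(7S,8S) configuration is kept.

**Step 13**
Reactants: 21 threo phenol-alcohol
Product: 23 (2S,3R)-2-methyl-6-(prop-2-en-1-yl)-3-(3,4,5-trimethoxyphenyl)-2,3-dihydro-1,4-benzodioxine, via oxyphosphonium phenoxide 22 (not isolated)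
Conditions: PPh3, DIAD, THF (0.02 M), 0 °C → rt
Reagents that add atoms: triphenylphosphine, c1ccc(cc1)P(c1ccccc1)c1ccccc1 (atoms only in intermediate 22, none in 23)
Why: Intramolecular Mitsunobu etherification in which the phenoxide displaces the benzylic oxyphosphonium in a 6-exo-tet SN2 with inversion (7S → 7R) while C8 stays S, giving the cis ring; the β-aryloxy group and the low-polarity medium disfavour ionisation.

## Compound list
1 | 5-bromo-2-hydroxybenzaldehyde | O=Cc1cc(Br)ccc1O | starting material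
2 | tert-butyl bromoacetate | BrCC(=O)OC(C)(C)C | starting material
3 | tert-butyl 2-(4-bromo-2-formylphenoxy)acetate | O=Cc1cc(Br)ccc1OCC(=O)OC(C)(C)C | intermediate
4 | tert-butyl 2-[4-bromo-2-(formyloxy)phenoxy]acetate | O=COc1cc(Br)ccc1OCC(=O)OC(C)(C)C | intermediate
5 | tert-butyl 2-(4-bromo-2-hydroxyphenoxy)acetate | Oc1cc(Br)ccc1OCC(=O)OC(C)(C)C | intermediate
6 | tert-butyl 2-{4-bromo-2-[(triisopropylsilyl)oxy]phenoxy}acetate | CC(C)[Si](Oc1cc(Br)ccc1OCC(=O)OC(C)(C)C)(C(C)C)C(C)C | intermediate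
7 | allyltributylstannane | C=CC[Sn](CCCC)(CCCC)CCCC | starting material
8 | tert-butyl 2-{4-allyl-2-[(triisopropylsilyl)oxy]phenoxy}acetate | C=CCc1ccc(OCC(=O)OC(C)(C)C)c(O[Si](C(C)C)(C(C)C)C(C)C)c1 | intermediate
9 | 2-{4-allyl-2-[(triisopropylsilyl)oxy]phenoxy}acetic acid | C=CCc1ccc(OCC(=O)O)c(O[Si](C(C)C)(C(C)C)C(C)C)c1 | intermediate
10 | (R)-4-benzyloxazolidin-2-one | O=C1N[C@H](Cc2ccccc2)CO1 | starting material
11 | mixed pivalic anhydride of 9 | C=CCc1ccc(OCC(=O)OC(=O)C(C)(C)C)c(O[Si](C(C)C)(C(C)C)C(C)C)c1 | intermediate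
12 | (R)-3-(2-{4-allyl-2-[(triisopropylsilyl)oxy]phenoxy}acetyl)-4-benzyloxazolidin-2-one | C=CCc1ccc(OCC(=O)N2[C@H](Cc3ccccc3)COC2=O)c(O[Si](C(C)C)(C(C)C)C(C)C)c1 | intermediate
13 | 3,4,5-trimethoxybenzaldehyde | COc1cc(C=O)cc(OC)c1OC | starting material
14 | (Z)-dibutylboron enolate of 12 | CCCCB(CCCC)O/C(=C\Oc1ccc(CC=C)cc1O[Si](C(C)C)(C(C)C)C(C)C)N1[C@H](Cc2ccccc2)COC1=O | intermediate
15 | dibutylboron aldolate, (2R,3S) | O=C(N1[C@H](Cc2ccccc2)COC1=O)[C@H](Oc1ccc(CC=C)cc1O[Si](C(C)C)(C(C)C)C(C)C)[C@@H](OB(CCCC)CCCC)c1cc(OC)c(OC)c(OC)c1 | intermediate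
16 | syn-aldol adduct, (4R)-auxiliary, (2R,3S) | O=C(N1[C@H](Cc2ccccc2)COC1=O)[C@H](Oc1ccc(CC=C)cc1O[Si](C(C)C)(C(C)C)C(C)C)[C@@H](O)c1cc(OC)c(OC)c(OC)c1 | intermediate
17 | 3-O-TBS ether of 16, (2R,3S) | O=C(N1[C@H](Cc2ccccc2)COC1=O)[C@H](Oc1ccc(CC=C)cc1O[Si](C(C)C)(C(C)C)C(C)C)[C@@H](O[Si](C)(C)C(C)(C)C)c1cc(OC)c(OC)c(OC)c1 | intermediate
18 | (2S,3S)-2-aryloxy-3-(TBS-oxy)-3-(3,4,5-trimethoxyphenyl)propan-1-ol (aryl = 4-allyl-2-TIPSO-phenyl) | OC[C@H](Oc1ccc(CC=C)cc1O[Si](C(C)C)(C(C)C)C(C)C)[C@@H](O[Si](C)(C)C(C)(C)C)c1cc(OC)c(OC)c(OC)c1 | intermediate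
19 | tosylate of 18, (2S,3S) | Cc1ccc(cc1)S(=O)(=O)OC[C@H](Oc1ccc(CC=C)cc1O[Si](C(C)C)(C(C)C)C(C)C)[C@@H](O[Si](C)(C)C(C)(C)C)c1cc(OC)c(OC)c(OC)c1 | intermediate
20 | (1S,2S)-bis-silyl ether with C9 = CH3 | C[C@H](Oc1ccc(CC=C)cc1O[Si](C(C)C)(C(C)C)C(C)C)[C@@H](O[Si](C)(C)C(C)(C)C)c1cc(OC)c(OC)c(OC)c1 | intermediate
21 | 5-allyl-2-{[(1S,2S)-1-hydroxy-1-(3,4,5-trimethoxyphenyl)propan-2-yl]oxy}phenol | C[C@H](Oc1ccc(CC=C)cc1O)[C@@H](O)c1cc(OC)c(OC)c(OC)c1 | intermediate
22 | C7-oxyphosphonium phenoxide zwitterion, (7S,8S) | C[C@H](Oc1ccc(CC=C)cc1[O-])[C@@H](O[P+](c1ccccc1)(c1ccccc1)c1ccccc1)c1cc(OC)c(OC)c(OC)c1 | intermediate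
23 | (2S,3R)-2-methyl-6-allyl-3-(3,4,5-trimethoxyphenyl)-2,3-dihydro-1,4-benzodioxine (cis; C7 R, C8 S) | C=CCc1ccc2c(c1)O[C@H](c1cc(OC)c(OC)c(OC)c1)[C@H](C)O2 | target

## Step count and risks
Total step count: 13. Longest linear sequence: 13 steps (1 → 23).

**Step 13** carries the highest risk. Partial ionisation of 22 would leak to the more stable trans isomer, and E2 loss would give an enol ether.
- The fallback sets out from 21 and comes back at 23. It resets C7 by substrate control instead of by SN2.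
- The phenol alone is silylated (TBSCl 1.05 equiv, imidazole, CH2Cl2, 0 °C) to give the phenol TBS ether F1.
- Dess–Martin periodinane oxidises the benzylic alcohol to the aryl ketone F2.
- Buffered TBAF/AcOH, which protects the enolisable C8, frees the phenol, and this closes onto the ketone as the cyclic hemiketal F3.
- Et3SiH/BF3·OEt2 in CH2Cl2 at −78 °C ionises it to the oxocarbenium ion F4.
- Hydride adds anti to the pseudoaxial C8 methyl group, placing aryl and methyl cis and giving 23.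

**Step 7** may suffer slow enolisation or lower diastereoselectivity with the bulky, Lewis-basic aryloxyacetyl imide.
- The fallback sets out from 9 and comes back at 18. It keeps the same C7–C8 aldol bond but uses a different auxiliary class and metal.
- Acid 9 is coupled with purchased (R)-4-benzylthiazolidine-2-thione (EDCI, DMAP, CH2Cl2) to give the N-acylthiazolidinethione F5.
- TiCl4, i-Pr2NEt and NMP in CH2Cl2 at −78 °C generate the chlorotitanium enolate F6.
- F6 adds to 13 through the non-chelated chair to give the Evans-syn aldol adduct F7, a yellow and easily purified compound.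
- TBSOTf/2,6-lutidine gives the TBS ether F8, and NaBH4 in THF/EtOH cleaves the very labile thione auxiliary directly to 18.

**Step 11** may give S–O cleavage back to 18 or E2 elimination at the congested β-branched tosylate. Any premature loss of TIPS would also let the phenoxide close the wrong ring onto C9.
- The fallback sets out from 18 and comes back at 20. It replaces polar displacement by a radical chain.
- An Appel-type iodination (I2, PPh3, imidazole, toluene, rt) gives the primary iodide F9.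
- F9 is reduced with concentrated Bu3SnH and Et3B/air in toluene at 0 °C.
- The low temperature and high hydride concentration outrun β-scission of the aryloxy group and leave the remote allyl group alone, giving 20.

## Further compounds
F1 | step 13 | (1S,2S)-2-{4-allyl-2-[(tert-butyldimethylsilyl)oxy]phenoxy}-1-(3,4,5-trimethoxyphenyl)propan-1-ol | C[C@H](Oc1ccc(CC=C)cc1O[Si](C)(C)C(C)(C)C)[C@@H](O)c1cc(OC)c(OC)c(OC)c1
F2 | step 13 | (2S)-2-{4-allyl-2-[(tert-butyldimethylsilyl)oxy]phenoxy}-1-(3,4,5-trimethoxyphenyl)propan-1-one | C[C@H](Oc1ccc(CC=C)cc1O[Si](C)(C)C(C)(C)C)C(=O)c1cc(OC)c(OC)c(OC)c1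
F3 | step 13 | (3S)-7-allyl-3-methyl-2-(3,4,5-trimethoxyphenyl)-2,3-dihydro-1,4-benzodioxin-2-ol (anomer mixture) | C=CCc1ccc2c(c1)OC(O)(c1cc(OC)c(OC)c(OC)c1)[C@H](C)O2
F4 | step 13 | (3S)-7-allyl-3-methyl-2-(3,4,5-trimethoxyphenyl)-3H-1,4-benzodioxin-1-ium (oxocarbenium ion) | C=CCc1ccc2c(c1)[O+]=C(c1cc(OC)c(OC)c(OC)c1)[C@H](C)O2
F5 | step 7 | 2-{4-allyl-2-[(triisopropylsilyl)oxy]phenoxy}-1-[(R)-4-benzyl-2-thioxothiazolidin-3-yl]ethan-1-one | C=CCc1ccc(OCC(=O)N2[C@H](Cc3ccccc3)CSC2=S)c(O[Si](C(C)C)(C(C)C)C(C)C)c1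
F6 | step 7 | (Z)-trichlorotitanium enolate of F5 | Cl[Ti](Cl)(Cl)O/C(=C\Oc1ccc(CC=C)cc1O[Si](C(C)C)(C(C)C)C(C)C)N1[C@H](Cc2ccccc2)CSC1=S
F7 | step 7 | (2R,3S)-syn-aldol adduct on (R)-4-benzylthiazolidine-2-thione | O=C(N1[C@H](Cc2ccccc2)CSC1=S)[C@H](Oc1ccc(CC=C)cc1O[Si](C(C)C)(C(C)C)C(C)C)[C@@H](O)c1cc(OC)c(OC)c(OC)c1
F8 | step 7 | 3-O-TBS ether of F7, (2R,3S) | O=C(N1[C@H](Cc2ccccc2)CSC1=S)[C@H](Oc1ccc(CC=C)cc1O[Si](C(C)C)(C(C)C)C(C)C)[C@@H](O[Si](C)(C)C(C)(C)C)c1cc(OC)c(OC)c(OC)c1
F9 | step 11 | (1S,2R)-2-aryloxy-1-(TBS-oxy)-3-iodo-1-(3,4,5-trimethoxyphenyl)propane (same geometry as 18; C2 is R because CH2I outranks C1) | IC[C@H](Oc1ccc(CC=C)cc1O[Si](C(C)C)(C(C)C)C(C)C)[C@@H](O[Si](C)(C)C(C)(C)C)c1cc(OC)c(OC)c(OC)c1
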